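**Retrosynthetic overview**

1. Kazinol A (18) ⇐ ester removal from flavan dipivalate 17 ⇐ (S)-1,3-diarylpropanol silyl ether 13, by closing the pyran ring (ring C) last, at the O1–C8a bond, through oxidative dearomatization / oxa-Michael addition / rearomatization.
2. Enabling feature: on ring A, O1 sits on C8a, which is ortho to C4a (the carbon carrying the C4–C3–C2 chain) and meta to the C7 hydroxyl, while that hydroxyl is para to C4a. Ring A is therefore a para-alkylphenol whose 4-methoxycyclohexa-2,5-dienone form has its β-carbon exactly at C8a, six atoms from the C2 oxygen, and re-aromatizes by loss of methanol.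
3. 13 ⇐ C2 stereocenter by asymmetric transfer hydrogenation of dihydrochalcone 10 ⇐ Heck arylation of allylic alcohol 8 with 4-iodophenol ⇐ aldehyde 6 + vinylmagnesium bromide.
4. Ring B aldehyde 6 ⇐ double aromatic Claisen rearrangement of the bis(1,1-dimethylallyl) ether 4 of 3,4-dihydroxybenzaldehyde (each oxygen has only one free ortho carbon).
5. Order of ring formation: rings A and B are bought as benzene rings; ring C is the only ring made (step 8).

Key step: step 8

Remark: flavan numbering is used (O1, C2, C3, C4, C4a to C8a; ring A = benzo ring, ring B = 2-aryl group, ring C = pyran ring); prenyl = 3-methylbut-2-en-1-yl, Piv = 2,2-dimethylpropanoyl, TES = triethylsilyl, aryl B = 3,4-bis(pivaloyloxy)-2,5-diprenylphenyl; starting materials 1, 2, 7 and 9 are assumed to be bought.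

**Route**

Step 1
Reactants: 1 3,4-dihydroxybenzaldehyde; 2 3-chloro-3-methylbut-1-yne (3 equiv)
Product: 3 3,4-bis[(2-methylbut-3-yn-2-yl)oxy]benzaldehyde
Conditions: CuCl2·2H2O (1 mol%), DBU, MeCN, 0 °C to rt
Reagents that add atoms: none
Why: Copper-catalyzed propargylic etherification, in which the tertiary propargylic chloride is ionized to a copper-bound allenylidene-type electrophile that each phenoxide captures at the tertiary carbon, is the usual way to make 1,1-dimethylpropargyl aryl ethers; no stereocenter is formed.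

Step 2
Reactants: 3 3,4-bis[(2-methylbut-3-yn-2-yl)oxy]benzaldehyde
Product: 4 3,4-bis[(2-methylbut-3-en-2-yl)oxy]benzaldehyde
Conditions: H2 (1 atm), Pd/CaCO3 poisoned with Pb(OAc)2, quinoline, EtOAc, rt
Reagents that add atoms: none
Why: Semihydrogenation of the two terminal alkynes over lead-poisoned palladium should stop at the alkene stage and leave the aldehyde and the aryl ethers untouched.

Step 3
Reactants: 4 3,4-bis[(2-methylbut-3-en-2-yl)oxy]benzaldehyde
Product: 6 3,4-bis(pivaloyloxy)-2,5-diprenylbenzaldehyde, via diprenylcatechol aldehyde 5 (not isolated)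
Conditions: N,N-diethylaniline, 150 °C; then PivCl, Et3N, DMAP (cat.), CH2Cl2, 0 °C to rt
Reagents that add atoms: pivaloyl chloride, CC(C)(C)C(=O)Cl
Why: Two aromatic Claisen rearrangements ([3,3], with the allyl inversion that turns each 1,1-dimethylallyl ether into a prenyl group) are forced into the single free ortho carbon of each oxygen (C2 for O3, C5 for O4), and catechol 5 is acylated in the same flask so that the ortho-prenylphenols cannot cyclize to chromans.

Step 4
Reactants: 6 3,4-bis(pivaloyloxy)-2,5-diprenylbenzaldehyde; 7 vinylmagnesium bromide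
Product: 8 rac-1-(aryl B)prop-2-en-1-ol
Conditions: THF, −78 °C; then aq NH4Cl
Reagents that add atoms: none
Why: Grignard 1,2-addition to the aldehyde at −78 °C is far faster than attack on the hindered aryl pivalates; the carbinol center is left racemic on purpose because step 5 erases it.

Step 5
Reactants: 8 rac-1-(aryl B)prop-2-en-1-ol; 9 4-iodophenol
Product: 10 1-(aryl B)-3-(4-hydroxyphenyl)propan-1-one
Conditions: Pd(OAc)2 (5 mol%), Bu4NCl, NaHCO3, DMF, 50 °C
Reagents that add atoms: none
Why: Heck arylation of a secondary allylic alcohol under ligand-free phase-transfer conditions: the arylpalladium species adds to the monosubstituted alkene rather than to the trisubstituted prenyl alkenes, β-hydride elimination toward the carbinol gives the enol, and tautomerization delivers the saturated ketone directly.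

Step 6
Reactants: 10 1-(aryl B)-3-(4-hydroxyphenyl)propan-1-one
Product: 11 (1S)-1-(aryl B)-3-(4-hydroxyphenyl)propan-1-ol
Conditions: RuCl[(S,S)-TsDPEN](p-cymene) (2 mol%), HCO2H/Et3N azeotrope, 30 °C
Reagents that add atoms: none
Why: Noyori–Ikariya asymmetric transfer hydrogenation of an aryl alkyl ketone: the (S,S)-TsDPEN ruthenium hydride should deliver hydride to the Re face through its CH/π-organized six-membered transition state, setting the S configuration of the future C2, while phenol, esters and prenyl alkenes are inert to the formate reductant.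

Step 7
Reactants: 11 (1S)-1-(aryl B)-3-(4-hydroxyphenyl)propan-1-ol
Product: 13 4-[(3S)-3-(aryl B)-3-(triethylsilyloxy)propyl]phenol, via bis-TES ether 12 (not isolated)
Conditions: TESCl, imidazole, CH2Cl2, 0 °C to rt; aqueous wash; then K2CO3 (0.2 equiv), MeOH, 0 °C
Reagents that add atoms: chlorotriethylsilane, CC[Si](Cl)(CC)CC
Why: Both hydroxyls are silylated and only the aryl silyl ether is then cleaved by catalytic carbonate in methanol, because phenoxide is a far better leaving group from silicon than the secondary alkoxide and the hindered pivalates resist methanolysis at 0 °C (standard selective desilylation).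

Step 8
Reactants: 13 4-[(3S)-3-(aryl B)-3-(triethylsilyloxy)propyl]phenol
Product: 17 (2S)-2-(aryl B)chroman-7-ol, via quinol methyl ether 14 (not isolated), via hydroxy dienone 15 (not isolated), via oxa-Michael adduct 16 (not isolated)
Conditions: PhI(OAc)2 (1.0 equiv), MeOH, 0 °C; then TsOH·H2O, 0 to 40 °C
Reagents that add atoms: none
Why: Proposed new method: PhI(OAc)2 oxidizes the para-alkylphenol of ring A and methanol captures the phenoxenium-type intermediate at C4a (the silyl ether cannot spirocyclize and also holds the cascade back until the oxidant is spent, which matters because 17 is itself an oxidizable para-alkylphenol), giving quinol ether 14; TsOH then cleaves the TES ether, the freed C2 hydroxyl of 15 adds to the adjacent β-carbon of the dienone (the future C8a) in an oxa-Michael addition that forms the O1–C8a bond, and the enol of adduct 16 loses methanol across C4a–C8a in an arene-hydrate-type elimination that restores ring A with the new oxygen meta to the C7 hydroxyl. The closest known reaction types are the dearomatization/Michael addition/rearomatization sequences that functionalize para-substituted phenols and anilines at the meta position through 4-methoxycyclohexadienones, and the acid-catalyzed oxa-Michael additions of tethered alcohols to cyclohexadienones; their use to close a chroman at the aryl–oxygen bond is the untested part, and the borrowed methoxy group is returned as methanol. Ring C closes in 6-exo-trig mode, the attacked alkene lying outside the new ring. No new stereocenter reaches the product: C4a and C8a of 16 arise as a mixture (either enone arm, either face) and every isomer converges on 17 when aromatization erases both, while C2, set in step 6, is never a reacting center. The step needs conjugate addition to win over ionization of the quinol ether, dienone–phenol shift and solvolysis of the benzylic C2–O bond; the six-membered chair-like approach, the mild acid and the two pivalates, which keep ring B too electron-poor to be oxidized by PhI(OAc)2 or to support a benzylic cation, are there to secure this.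

Step 9
Reactants: 17 (2S)-2-(aryl B)chroman-7-ol
Product: 18 Kazinol A
Conditions: i-Bu2AlH (DIBAL-H, excess), CH2Cl2, −78 °C; then aq potassium sodium tartrate
Reagents that add atoms: none
Why: Hydride reduction of the two aryl pivalates releases the phenols as aluminium phenoxides under reducing, non-protic conditions, so the air-sensitive catechol is not oxidized, the prenyl alkenes are untouched, and no phenoxide-driven opening of ring C at C2 can scramble the stereocenter.

**Compound list**

1 | 3,4-dihydroxybenzaldehyde | O=Cc1ccc(O)c(O)c1 | starting material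
2 | 3-chloro-3-methylbut-1-yne | C#CC(C)(C)Cl | starting material
3 | 3,4-bis[(2-methylbut-3-yn-2-yl)oxy]benzaldehyde | O=Cc1ccc(OC(C)(C)C#C)c(OC(C)(C)C#C)c1 | intermediate
4 | 3,4-bis[(2-methylbut-3-en-2-yl)oxy]benzaldehyde | O=Cc1ccc(OC(C)(C)C=C)c(OC(C)(C)C=C)c1 | intermediate
5 | 3,4-dihydroxy-2,5-bis(3-methylbut-2-en-1-yl)benzaldehyde (not isolated) | CC(C)=CCc1cc(C=O)c(CC=C(C)C)c(O)c1O | intermediate
6 | 3,4-bis(pivaloyloxy)-2,5-bis(3-methylbut-2-en-1-yl)benzaldehyde | CC(C)=CCc1cc(C=O)c(CC=C(C)C)c(OC(=O)C(C)(C)C)c1OC(=O)C(C)(C)C | intermediate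
7 | vinylmagnesium bromide | C=C[Mg]Br | starting material
8 | rac-1-[3,4-bis(pivaloyloxy)-2,5-diprenylphenyl]prop-2-en-1-ol | CC(C)=CCc1cc(C(O)C=C)c(CC=C(C)C)c(OC(=O)C(C)(C)C)c1OC(=O)C(C)(C)C | intermediate
9 | 4-iodophenol | Oc1ccc(I)cc1 | starting material
10 | 1-[3,4-bis(pivaloyloxy)-2,5-diprenylphenyl]-3-(4-hydroxyphenyl)propan-1-one | CC(C)=CCc1cc(C(=O)CCc2ccc(O)cc2)c(CC=C(C)C)c(OC(=O)C(C)(C)C)c1OC(=O)C(C)(C)C | intermediate
11 | (1S)-1-[3,4-bis(pivaloyloxy)-2,5-diprenylphenyl]-3-(4-hydroxyphenyl)propan-1-ol | CC(C)=CCc1cc([C@H](CCc2ccc(O)cc2)O)c(CC=C(C)C)c(OC(=O)C(C)(C)C)c1OC(=O)C(C)(C)C | intermediate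
12 | (1S)-1-[3,4-bis(pivaloyloxy)-2,5-diprenylphenyl]-1-(triethylsilyloxy)-3-[4-(triethylsilyloxy)phenyl]propane (not isolated) | CC(C)=CCc1cc([C@H](CCc2ccc(O[Si](CC)(CC)CC)cc2)O[Si](CC)(CC)CC)c(CC=C(C)C)c(OC(=O)C(C)(C)C)c1OC(=O)C(C)(C)C | intermediate
13 | 4-[(3S)-3-[3,4-bis(pivaloyloxy)-2,5-diprenylphenyl]-3-(triethylsilyloxy)propyl]phenol | CC(C)=CCc1cc([C@H](CCc2ccc(O)cc2)O[Si](CC)(CC)CC)c(CC=C(C)C)c(OC(=O)C(C)(C)C)c1OC(=O)C(C)(C)C | intermediate
14 | 4-methoxy-4-[(3S)-3-[3,4-bis(pivaloyloxy)-2,5-diprenylphenyl]-3-(triethylsilyloxy)propyl]cyclohexa-2,5-dien-1-one (not isolated) | CC(C)=CCc1cc([C@H](CCC2(OC)C=CC(=O)C=C2)O[Si](CC)(CC)CC)c(CC=C(C)C)c(OC(=O)C(C)(C)C)c1OC(=O)C(C)(C)C | intermediate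
15 | 4-[(3S)-3-[3,4-bis(pivaloyloxy)-2,5-diprenylphenyl]-3-hydroxypropyl]-4-methoxycyclohexa-2,5-dien-1-one (not isolated) | CC(C)=CCc1cc([C@H](CCC2(OC)C=CC(=O)C=C2)O)c(CC=C(C)C)c(OC(=O)C(C)(C)C)c1OC(=O)C(C)(C)C | intermediate
16 | (2S)-2-[3,4-bis(pivaloyloxy)-2,5-diprenylphenyl]-4a-methoxy-2,3,4,4a,8,8a-hexahydro-7H-chromen-7-one (not isolated; mixture of C4a/C8a diastereomers, only C2 defined) | CC(C)=CCc1cc([C@@H]2CCC3(OC)C=CC(=O)CC3O2)c(CC=C(C)C)c(OC(=O)C(C)(C)C)c1OC(=O)C(C)(C)C | intermediate
17 | (2S)-2-[3,4-bis(pivaloyloxy)-2,5-diprenylphenyl]chroman-7-ol | CC(C)=CCc1cc([C@@H]2CCc3ccc(O)cc3O2)c(CC=C(C)C)c(OC(=O)C(C)(C)C)c1OC(=O)C(C)(C)C | intermediate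
18 | Kazinol A, (2S)-2-[3,4-dihydroxy-2,5-bis(3-methylbut-2-en-1-yl)phenyl]chroman-7-ol | CC(C)=CCc1cc([C@@H]2CCc3ccc(O)cc3O2)c(CC=C(C)C)c(O)c1O | target

**Step count and risks**

Total step count: 9. Longest linear sequence: 9 steps (1 to 18).

Steps most likely to fail:

Step 8 (Proposed new method). What may go wrong: the oxa-Michael closure may lose to acid-induced ionization or dienone–phenol rearrangement of the quinol ether, the adduct may fail to shed methanol, or leftover oxidant may attack the product phenol. The fallback uses known chemistry, an intramolecular palladium-catalyzed aryl etherification of a secondary alcohol, which does not break the carbinol C–O bond and so should retain configuration. It sets out from 8 and comes back at 18. Allylic alcohol 8 is arylated under the step 5 conditions with purchased 3-bromo-4-iodophenol (Oc1ccc(I)c(Br)c1; the C–I bond should react selectively) to give 1-(aryl B)-3-(2-bromo-4-hydroxyphenyl)propan-1-one F1. Transfer hydrogenation as in step 6 should give (1S)-1-(aryl B)-3-(2-bromo-4-hydroxyphenyl)propan-1-ol F2. PivCl/Et3N at 0 °C should acylate the phenol only, giving 3-bromo-4-[(3S)-3-(aryl B)-3-hydroxypropyl]phenyl pivalate F3. Pd(OAc)2, 2-(di-tert-butylphosphino)-1,1'-binaphthyl, Cs2CO3, toluene, 70 °C should form the O1–C8a bond and give (2S)-2-(aryl B)chroman-7-yl pivalate F4. DIBAL-H as in step 9 then removes all three esters and gives 18.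

Step 3. What may go wrong: fragmentation of the tertiary allyl ethers to phenol and isoprene, or cyclization of the first-formed ortho-prenylphenol, may outrun the [3,3] shift into the crowded C2 position; the same crowding could already stall the second etherification in step 1. The fallback sets out from 1 and comes back at 6, bypassing steps 1 to 3. Allyl bromide/K2CO3/DMF should give 3,4-bis(allyloxy)benzaldehyde F5. A thermal double Claisen rearrangement (N,N-diethylaniline, 190 °C; again one free ortho carbon per oxygen) should give 2,5-diallyl-3,4-dihydroxybenzaldehyde F6. PivCl/Et3N/DMAP should give 2,5-diallyl-3,4-bis(pivaloyloxy)benzaldehyde F7. Twofold olefin cross-metathesis with 2-methylbut-2-ene (second-generation Grubbs catalyst, CH2Cl2, 40 °C) should turn both allyl groups into prenyl groups and give 6.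

Step 5. What may go wrong: β-hydride elimination away from the carbinol (giving the arylated allylic alcohol), palladium-hydride migration of the prenyl double bonds, or poor turnover with the free iodophenol. The fallback sets out from 8 and comes back at 10. MnO2 in CH2Cl2 should oxidize the allylic benzylic alcohol to 1-(aryl B)prop-2-en-1-one F8. Rhodium-catalyzed conjugate addition (Hayashi–Miyaura) of purchased 4-hydroxyphenylboronic acid ([Rh(OH)(cod)]2, dioxane/H2O, 40 °C) should give 10.

**Further compounds**

F1 | step 8 | 1-[3,4-bis(pivaloyloxy)-2,5-diprenylphenyl]-3-(2-bromo-4-hydroxyphenyl)propan-1-one | CC(C)=CCc1cc(C(=O)CCc2ccc(O)cc2Br)c(CC=C(C)C)c(OC(=O)C(C)(C)C)c1OC(=O)C(C)(C)C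
F2 | step 8 | (1S)-1-[3,4-bis(pivaloyloxy)-2,5-diprenylphenyl]-3-(2-bromo-4-hydroxyphenyl)propan-1-ol | CC(C)=CCc1cc([C@H](CCc2ccc(O)cc2Br)O)c(CC=C(C)C)c(OC(=O)C(C)(C)C)c1OC(=O)C(C)(C)C
F3 | step 8 | 3-bromo-4-[(3S)-3-[3,4-bis(pivaloyloxy)-2,5-diprenylphenyl]-3-hydroxypropyl]phenyl pivalate | CC(C)=CCc1cc([C@H](CCc2ccc(OC(=O)C(C)(C)C)cc2Br)O)c(CC=C(C)C)c(OC(=O)C(C)(C)C)c1OC(=O)C(C)(C)C
F4 | step 8 | (2S)-2-[3,4-bis(pivaloyloxy)-2,5-diprenylphenyl]chroman-7-yl pivalate | CC(C)=CCc1cc([C@@H]2CCc3ccc(OC(=O)C(C)(C)C)cc3O2)c(CC=C(C)C)c(OC(=O)C(C)(C)C)c1OC(=O)C(C)(C)C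
F5 | step 3 | 3,4-bis(allyloxy)benzaldehyde | O=Cc1ccc(OCC=C)c(OCC=C)c1
F6 | step 3 | 2,5-diallyl-3,4-dihydroxybenzaldehyde | C=CCc1cc(C=O)c(CC=C)c(O)c1O
F7 | step 3 | 2,5-diallyl-3,4-bis(pivaloyloxy)benzaldehyde | C=CCc1cc(C=O)c(CC=C)c(OC(=O)C(C)(C)C)c1OC(=O)C(C)(C)C
F8 | step 5 | 1-[3,4-bis(pivaloyloxy)-2,5-diprenylphenyl]prop-2-en-1-one | CC(C)=CCc1cc(C(=O)C=C)c(CC=C(C)C)c(OC(=O)C(C)(C)C)c1OC(=O)C(C)(C)C
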